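The route rests on disconnecting the pyran ring of the 2H-chromene at O1–C2 and C4–C4a, back to an enal and a phenol. One operation, a chiral-acid-catalysed condensation/oxa-6π electrocyclisation, joins (2E)-3-methyl-5-[(1S,2S)-1,2,3-trimethylcyclohex-3-enyl]pent-2-enal to 4,5,6-trimethoxyresorcinol, making the C4–C4a bond, then the O1–C2 bond and the C2 quaternary centre. It exploits the C5 hydroxyl beside C4a: the arene precursor is a symmetric resorcinol whose only C–H carbon (future C4a) lies between two equivalent OH groups. The enal's cis-1,2-dimethyl quaternary pair comes from an enantioselective endo Diels–Alder reaction of a 2-substituted acrolein, whose formyl group is then reduced to methyl.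

Key step: step 9

Remark on the chemistry: the absolute sense of induction of the chiral catalyst in step 3 is assigned by analogy and cannot be predicted with certainty; the mirror-image catalyst is used if the opposite sense is found. The enantiomer of the chiral acid that gives the 2R chromene is used in step 9. Chromene numbering: O1, C2, C3, C4, C4a, C5–C8, C8a.

Step 1
Reactants: 1 hex-5-yn-1-ol
Product: 2 hex-5-ynal
Conditions: TEMPO (10 mol %), PhI(OAc)2, CH2Cl2, rt
Reagents that add atoms: none
Why: Oxoammonium-mediated (TEMPO) oxidation of a primary alcohol should stop at the aldehyde and leave the terminal alkyne untouched.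

Step 2
Reactants: 2 hex-5-ynal
Product: 3 2-methylidenehex-5-ynal
Conditions: aq. HCHO (37 %), pyrrolidine (10 mol %), propionic acid (10 mol %), i-PrOH, 45 °C
Reagents that add atoms: formaldehyde, C=O
Why: Amine/acid-catalysed Mannich condensation–elimination (α-methylenation of an aldehyde) should give the 2-substituted acrolein, the alkyne being inert without a copper salt.

Step 3
Reactants: 3 2-methylidenehex-5-ynal; 4 (3E)-3-methylpenta-1,3-diene
Product: 5 (1R,2R)-1-(but-3-yn-1-yl)-2,3-dimethylcyclohex-3-ene-1-carbaldehyde
Conditions: (S)-3,3-diphenyl-1-(o-tolyl)tetrahydro-1H,3H-pyrrolo[1,2-c][1,3,2]oxazaborole activated with Tf2NH (20 mol %), CH2Cl2, −78 to −40 °C, excess 4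
Reagents that add atoms: none
Why: Catalytic enantioselective Diels–Alder reaction of a 2-substituted acrolein bound to a chiral cationic oxazaborolidinium: the dienophile CH2 should bond to the unsubstituted diene terminus (the terminal methyl being the stronger director), the formyl-endo transition state places CHO cis to the C2 methyl and the butynyl arm trans, and the catalyst shields one face of the enal so that C1 and C2 are set together.

Step 4
Reactants: 5 (1R,2R)-1-(but-3-yn-1-yl)-2,3-dimethylcyclohex-3-ene-1-carbaldehyde
Product: 7 4-[(1S,2S)-1,2,3-trimethylcyclohex-3-en-1-yl]but-1-yne, via tosylhydrazone 6 (not isolated)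
Conditions: TsNHNH2, EtOH, 50 °C; then catecholborane, CHCl3, 0 °C; NaOAc·3H2O, reflux
Reagents that add atoms: none
Why: Caglioti-type reduction: hydroboration of the hydrazone C=N, loss of sulfinate and N2 extrusion from the alkyldiazene should turn the neopentyl CHO into CH3 under mild non-basic conditions, so the alkyne, the alkene and both stereocentres (no α-hydrogen) are untouched and the new methyl is cis to the C2 methyl.

Step 5
Reactants: 7 4-[(1S,2S)-1,2,3-trimethylcyclohex-3-en-1-yl]but-1-yne
Product: 10 (2E)-3-methyl-5-[(1S,2S)-1,2,3-trimethylcyclohex-3-en-1-yl]pent-2-en-1-ol, via alkenyldimethylalane 8 (not isolated), via lithium alkenylalanate 9 (not isolated)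
Conditions: AlMe3 (2 equiv), Cp2ZrCl2 (0.25 equiv), CH2Cl2, 0 °C to rt; then n-BuLi, THF, −78 °C; (CH2O)n, −78 °C to rt; H2O work-up
Reagents that add atoms: trimethylaluminium, C[Al](C)C; formaldehyde (as paraformaldehyde), C=O
Why: Negishi zirconium-catalysed carboalumination adds Me and Al syn across the terminal alkyne with Al on the terminal carbon, and hydroxymethylation of the derived alanate with retention should give the (E)-trisubstituted allylic alcohol.

Step 6
Reactants: 10 (2E)-3-methyl-5-[(1S,2S)-1,2,3-trimethylcyclohex-3-en-1-yl]pent-2-en-1-ol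
Product: 11 (2E)-3-methyl-5-[(1S,2S)-1,2,3-trimethylcyclohex-3-en-1-yl]pent-2-enal
Conditions: TEMPO (10 mol %), PhI(OAc)2, CH2Cl2, rt
Reagents that add atoms: none
Why: TEMPO-mediated oxidation of an allylic alcohol should give the enal without over-oxidation and without touching the ring alkene.

Step 7
Reactants: 12 1,2,3-trimethoxybenzene
Product: 13 1,5-dibromo-2,3,4-trimethoxybenzene
Conditions: NBS (2.2 equiv), MeCN, rt to 50 °C
Reagents that add atoms: N-bromosuccinimide, O=C1CCC(=O)N1Br
Why: Electrophilic aromatic bromination should take the two positions that are each ortho to one outer methoxy group and para to the other, leaving the carbon between them (para only to the twisted central OMe) unsubstituted.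

Step 8
Reactants: 13 1,5-dibromo-2,3,4-trimethoxybenzene
Product: 14 4,5,6-trimethoxybenzene-1,3-diol
Conditions: Pd2(dba)3 (2 mol %), tBuXPhos (8 mol %), KOH, 1,4-dioxane/H2O, 100 °C, argon; then aq. HCl
Reagents that add atoms: potassium hydroxide, [K+].[OH-]
Why: Palladium-catalysed hydroxylation of aryl bromides (C–O cross-coupling with hydroxide and a bulky biarylphosphine) should convert both C–Br bonds, the electron-rich diol being kept under argon and acidified cold.

Step 9
Reactants: 11 (2E)-3-methyl-5-[(1S,2S)-1,2,3-trimethylcyclohex-3-en-1-yl]pent-2-enal; 14 4,5,6-trimethoxybenzene-1,3-diol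
Product: 17 (2R)-6,7,8-trimethoxy-2-methyl-2-{2-[(1S,2S)-1,2,3-trimethylcyclohex-3-en-1-yl]ethyl}-2H-chromen-5-ol, via benzylic carbinol 15 (not isolated), via ortho-quinone methide 16 (not isolated)
Conditions: enantiopure 3,3'-bis(2,4,6-triisopropylphenyl)-1,1'-binaphthyl-2,2'-diyl N-triflylphosphoramide (10 mol %), 5 Å molecular sieves, toluene, −20 °C to rt, argon, dark
Reagents that add atoms: none
Why: Proposed new method: the chiral acid activates enal 11 for Friedel–Crafts 1,2-addition by the only aromatic C–H carbon of 14 (C4–C4a bond, carbinol 15), ionises 15 with loss of water to the ortho-quinone methide 16 (a 1-oxatriene held as a hydrogen-bonded contact ion pair with the chiral phosphoramide anion), and 16 closes by oxa-6π electrocyclisation to form the O1–C2 bond. The closest known reactions are the achiral amine-salt-mediated phenol–enal chromene annulation (Knoevenagel condensation/oxa-6π electrocyclisation) and the chiral N-triflylphosphoramide-catalysed cyclisation of preformed ortho-hydroxyaryl allylic alcohols to 2H-chromenes through chiral contact ion pairs; merging the two intermolecularly for an all-alkyl quaternary C2 is not established. The pyran ring closes by thermal disrotatory 6π electrocyclisation of the oxatriene, equivalent to 6-endo C–O collapse of the ion pair. The new stereocentre C2 is set by the catalyst, whose anion is bound to the quinone methide oxygen and the flanking phenol OH and so biases the sense of rotation, because the side-chain stereocentres are too remote to do so. The step needs 1,2- over 1,4-addition, secured by the β,β-disubstituted enal, and site selectivity, secured by the resorcinol having a single C–H between two equivalent OH groups, so either oxygen gives the same chromene and no second annulation is possible. The product is kept in the dark and cold to avoid reversible ring opening that would erode the C2 configuration.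

Compound list
1 | hex-5-yn-1-ol | OCCCCC#C | starting material
2 | hex-5-ynal | O=CCCCC#C | intermediate
3 | 2-methylidenehex-5-ynal | C=C(C=O)CCC#C | intermediate
4 | (3E)-3-methylpenta-1,3-diene | C=C/C(C)=C/C | starting material
5 | (1R,2R)-1-(but-3-yn-1-yl)-2,3-dimethylcyclohex-3-ene-1-carbaldehyde | C#CCC[C@]1(C=O)CCC=C(C)[C@H]1C | intermediate
6 | N'-{[(1R,2R)-1-(but-3-yn-1-yl)-2,3-dimethylcyclohex-3-en-1-yl]methylidene}-4-methylbenzenesulfonohydrazide (tosylhydrazone) | C#CCC[C@]1(C=NNS(=O)(=O)c2ccc(C)cc2)CCC=C(C)[C@H]1C | intermediate (not isolated)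
7 | 4-[(1S,2S)-1,2,3-trimethylcyclohex-3-en-1-yl]but-1-yne | C#CCC[C@]1(C)CCC=C(C)[C@H]1C | intermediate
8 | dimethyl{(1E)-2-methyl-4-[(1S,2S)-1,2,3-trimethylcyclohex-3-en-1-yl]but-1-en-1-yl}alane | C[Al](C)/C=C(\C)CC[C@]1(C)CCC=C(C)[C@H]1C | intermediate (not isolated)
9 | lithium butyl(dimethyl){(1E)-2-methyl-4-[(1S,2S)-1,2,3-trimethylcyclohex-3-en-1-yl]but-1-en-1-yl}alanate | [Li+].CCCC[Al-](C)(C)/C=C(\C)CC[C@]1(C)CCC=C(C)[C@H]1C | intermediate (not isolated)
10 | (2E)-3-methyl-5-[(1S,2S)-1,2,3-trimethylcyclohex-3-en-1-yl]pent-2-en-1-ol | OC/C=C(\C)CC[C@]1(C)CCC=C(C)[C@H]1C | intermediate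
11 | (2E)-3-methyl-5-[(1S,2S)-1,2,3-trimethylcyclohex-3-en-1-yl]pent-2-enal | O=C/C=C(\C)CC[C@]1(C)CCC=C(C)[C@H]1C | intermediate
12 | 1,2,3-trimethoxybenzene | COc1cccc(OC)c1OC | starting material
13 | 1,5-dibromo-2,3,4-trimethoxybenzene | COc1c(Br)cc(Br)c(OC)c1OC | intermediate
14 | 4,5,6-trimethoxybenzene-1,3-diol | COc1c(O)cc(O)c(OC)c1OC | intermediate
15 | 2-{(2E)-1-hydroxy-3-methyl-5-[(1S,2S)-1,2,3-trimethylcyclohex-3-en-1-yl]pent-2-en-1-yl}-4,5,6-trimethoxybenzene-1,3-diol (carbinol epimers) | COc1c(O)c(C(O)/C=C(\C)CC[C@]2(C)CCC=C(C)[C@H]2C)c(O)c(OC)c1OC | intermediate (not isolated)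
16 | 5-hydroxy-2,3,4-trimethoxy-6-{(2E)-3-methyl-5-[(1S,2S)-1,2,3-trimethylcyclohex-3-en-1-yl]pent-2-en-1-ylidene}cyclohexa-2,4-dien-1-one (ortho-quinone methide) | O=C1C(OC)=C(OC)C(OC)=C(O)C1=C/C=C(\C)CC[C@]2(C)CCC=C(C)[C@H]2C | intermediate (not isolated)
17 | (2R)-6,7,8-trimethoxy-2-methyl-2-{2-[(1S,2S)-1,2,3-trimethylcyclohex-3-en-1-yl]ethyl}-2H-chromen-5-ol | COc1c(O)c2c(c(OC)c1OC)O[C@](C)(CC[C@]1(C)CCC=C(C)[C@H]1C)C=C2 | target

Total step count: 9
Longest linear sequence: 7 steps (steps 1–6, then step 9)

Steps most likely to fail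

Step 9. The ion pair may discriminate poorly between the methyl group and the alkyl arm at C2, or acid-promoted re-ionisation of the electron-rich chromene may erode the C2 configuration. The fallback gives up catalyst control and sets out from 11 and 14. The known thermal annulation with ethylenediammonium diacetate in toluene at 110 °C should give target 17 together with its C2 epimer (2S)-6,7,8-trimethoxy-2-methyl-2-{2-[(1S,2S)-1,2,3-trimethylcyclohex-3-en-1-yl]ethyl}-2H-chromen-5-ol F1. The two are diastereomers and would be separated by preparative HPLC on a cellulose carbamate chiral stationary phase. F1 can be re-equilibrated by UV irradiation (reversible oxa-6π opening) and recycled. The fallback comes back to the route at 17.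

Step 3. Facial control by the boron catalyst may be insufficient, and the formyl-exo pathway or the regioisomeric orientation directed by the internal diene methyl may compete. The fallback replaces asymmetric catalysis by resolution and sets out from 3 and 4. Cycloaddition promoted by EtAlCl2 (ethylaluminium dichloride) in CH2Cl2 at −78 °C, the robust endo manifold, should give 5 together with its enantiomer (1S,2S)-1-(but-3-yn-1-yl)-2,3-dimethylcyclohex-3-ene-1-carbaldehyde F2. Condensation of the mixture with (1R,2R)-N,N'-dimethyl-1,2-diphenylethane-1,2-diamine (MgSO4, Et2O) gives two diastereomeric aminals, (4R,5R)-2-[(1R,2R)-1-(but-3-yn-1-yl)-2,3-dimethylcyclohex-3-en-1-yl]-1,3-dimethyl-4,5-diphenylimidazolidine F3 and (4R,5R)-2-[(1S,2S)-1-(but-3-yn-1-yl)-2,3-dimethylcyclohex-3-en-1-yl]-1,3-dimethyl-4,5-diphenylimidazolidine F4, which would be separated by chromatography. Mild biphasic hydrolysis of F3 (aq. HCl/Et2O, 0 °C) returns the route to 5.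

Step 8. The double C–O coupling may stop at the mono-phenol or give protodebromination, and the very electron-rich diol may oxidise in hot base. The fallback makes the C–O bonds by C–B oxidation and sets out from 13. Double Miyaura borylation (bis(pinacolato)diboron, Pd(dppf)Cl2, KOAc, 1,4-dioxane, 90 °C) should give 2,2'-(4,5,6-trimethoxy-1,3-phenylene)bis(4,4,5,5-tetramethyl-1,3,2-dioxaborolane) F5. Oxidation with H2O2/NaOH in THF/H2O at 0 °C under argon and acidic work-up returns the route to 14.

Further compounds
F1 | step 9 | (2S)-6,7,8-trimethoxy-2-methyl-2-{2-[(1S,2S)-1,2,3-trimethylcyclohex-3-en-1-yl]ethyl}-2H-chromen-5-ol | COc1c(O)c2c(c(OC)c1OC)O[C@@](C)(CC[C@]1(C)CCC=C(C)[C@H]1C)C=C2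
F2 | step 3 | (1S,2S)-1-(but-3-yn-1-yl)-2,3-dimethylcyclohex-3-ene-1-carbaldehyde | C#CCC[C@@]1(C=O)CCC=C(C)[C@@H]1C
F3 | step 3 | (4R,5R)-2-[(1R,2R)-1-(but-3-yn-1-yl)-2,3-dimethylcyclohex-3-en-1-yl]-1,3-dimethyl-4,5-diphenylimidazolidine | C#CCC[C@]1(C2N(C)[C@H](c3ccccc3)[C@@H](c3ccccc3)N2C)CCC=C(C)[C@H]1C
F4 | step 3 | (4R,5R)-2-[(1S,2S)-1-(but-3-yn-1-yl)-2,3-dimethylcyclohex-3-en-1-yl]-1,3-dimethyl-4,5-diphenylimidazolidine | C#CCC[C@@]1(C2N(C)[C@H](c3ccccc3)[C@@H](c3ccccc3)N2C)CCC=C(C)[C@@H]1C
F5 | step 8 | 2,2'-(4,5,6-trimethoxy-1,3-phenylene)bis(4,4,5,5-tetramethyl-1,3,2-dioxaborolane) | COc1c(B2OC(C)(C)C(C)(C)O2)cc(B2OC(C)(C)C(C)(C)O2)c(OC)c1OC
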